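## Retrosynthetic overview

1. Target 14 ⇐ anti‑selective Rubottom oxidation at C3 and global MOM/TMS removal ⇐ (2S)‑enol silane 12.
2. 12 ⇐ C2–C1′ disconnection: enantioselective, dearomative Rh‑catalysed 1,4‑arylation of the heteroaromatic chromone 7 with the arylzinc from bromide 10, the enolate trapped as its TMS ether. The catalyst sets C2; C3 is later relayed from C2.
3. 7 ⇐ enaminone annulation of 5 ⇐ regioselective bis‑MOM protection ⇐ symmetry‑breaking mono‑C‑prenylation of phloroacetophenone 1.
4. 10 ⇐ MOM protection ⇐ ortho‑C‑prenylation of 4‑bromophenol 8.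
5. Ring order: A and B rings are bought as benzenoid feedstocks; the pyranone C ring is closed as an aromatic chromone (step 3) and then dearomatised (step 6).

Assumption 1: (S)‑BINAP/Rh–aryl is assumed to attack the chromone face that gives (2S), by analogy with its sense on cyclic enones; if the sense is opposite, (R)‑BINAP is used with no other change.
Assumption 2: in step 2 the 2‑OH, flanked by prenyl and C=O, is assumed to be the hydroxyl left unprotected; the minor regioisomer is removed by chromatography.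

## Route

**Step 1**
Reactants: 1, 2,4,6‑trihydroxyacetophenone; 2, prenyl bromide
Product: 3, 1‑[2,4,6‑trihydroxy‑3‑(3‑methylbut‑2‑en‑1‑yl)phenyl]ethanone
Conditions: 2 (1.0 equiv, slow addition), DBU (1.1 equiv), THF, 0 °C → rt
Reagents that add atoms: prenyl bromide, CC(C)=CCBr
Why: C‑alkylation of the ambident phloroglucinol‑type phenoxide (Friedel–Crafts‑type C‑allylation); the two ring CH positions are equivalent, so one mono‑C‑prenyl product forms and the ring symmetry is broken; no stereocentre.

**Step 2**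
Reactants: 3; 4, chloromethyl methyl ether (MOMCl)
Product: 5, 1‑[2‑hydroxy‑4,6‑bis(methoxymethoxy)‑3‑(3‑methylbut‑2‑en‑1‑yl)phenyl]ethanone
Conditions: MOMCl (2.2 equiv), i‑Pr2NEt (3 equiv), CH2Cl2, 0 °C → rt
Reagents that add atoms: MOMCl, COCCl
Why: Williamson‑type O‑alkylation; the non‑chelated 4‑OH and the less hindered 6‑OH react, while the 2‑OH (between prenyl and acetyl, hydrogen‑bonded to C=O) stays free.

**Step 3**
Reactants: 5; 6, N,N‑dimethylformamide dimethyl acetal (DMF‑DMA)
Product: 7, 5,7‑bis(methoxymethoxy)‑8‑(3‑methylbut‑2‑en‑1‑yl)‑4H‑chromen‑4‑one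
Conditions: DMF‑DMA (3 equiv), toluene, 95 °C; then AcOH, CH2Cl2, 40 °C
Reagents that add atoms: DMF‑DMA, COC(OC)N(C)C (supplies C2–H)
Why: enaminone formation followed by 6‑endo oxa‑Michael addition and loss of Me2NH (enaminone chromone synthesis); only the free 2‑OH can close, which fixes the prenyl at C8; AcOH is too weak to cleave aryl MOM ethers.

**Step 4**
Reactants: 8, 4‑bromophenol; 2, prenyl bromide
Product: 9, 4‑bromo‑2‑(3‑methylbut‑2‑en‑1‑yl)phenol
Conditions: NaH (1.0 equiv), toluene, 0 °C; then 2 (1.0 equiv), rt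
Reagents that add atoms: prenyl bromide, CC(C)=CCBr
Why: ortho‑selective C‑alkylation of a tight sodium phenoxide ion pair in a non‑polar solvent, with the para position blocked by Br.

**Step 5**
Reactants: 9; 4, MOMCl
Product: 10, 4‑bromo‑1‑(methoxymethoxy)‑2‑(3‑methylbut‑2‑en‑1‑yl)benzene
Conditions: MOMCl (1.3 equiv), i‑Pr2NEt (1.5 equiv), CH2Cl2, 0 °C → rt
Reagents that add atoms: MOMCl, COCCl
Why: standard phenol O‑alkylation; the MOM ether tolerates the later halogen–lithium exchange.

**Step 6 (key step)**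
Reactants: 10; 7; 11, chlorotrimethylsilane (TMSCl)
Product: 12, trimethyl({(2S)‑5,7‑bis(methoxymethoxy)‑2‑[4‑(methoxymethoxy)‑3‑(3‑methylbut‑2‑en‑1‑yl)phenyl]‑8‑(3‑methylbut‑2‑en‑1‑yl)‑2H‑chromen‑4‑yl}oxy)silane (used crude)
Conditions: 10 (1.6 equiv), t‑BuLi (3.2 equiv), THF, −78 °C; ZnCl2 (1.7 equiv), −78 → 0 °C; then 7 (1.0 equiv), [RhCl((S)‑BINAP)]2 (3 mol % Rh), TMSCl (1.6 equiv), THF, 20 °C; cold NaHCO3 wash
Reagents that add atoms: TMSCl, C[Si](C)(C)Cl
Why: Proposed new method: Zn→Rh transmetalation gives (S)‑BINAP–Rh–Ar, which carbometalates the chromone C2=C3 bond (aryl to C2) on one enantioface to set (2S) and dearomatise the γ‑pyrone, and TMSCl silylates the oxa‑π‑allyl rhodium enolate before it can ring‑open (E1cB), regenerating Rh–Cl; the closest known reactions are Rh/BINAP 1,4‑additions of ArZnCl/TMSCl to 4‑quinolones and 2,3‑dihydro‑4‑pyridones and Rh‑catalysed 1,4‑additions of arylboronic acids to chromones (Hayashi–Miyaura type).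

**Step 7**
Reactants: 12; 13, dimethyldioxirane (DMDO)
Product: 14, Lespedezaflavanone C, (2R,3R)‑3,5,7‑trihydroxy‑2‑[4‑hydroxy‑3‑(3‑methylbut‑2‑en‑1‑yl)phenyl]‑8‑(3‑methylbut‑2‑en‑1‑yl)chroman‑4‑one
Conditions: DMDO (1.05 equiv, acetone), CH2Cl2, −78 °C; Me2S; concentrate; then 3 M aq. HCl/MeOH (1:4), 40 °C, stopped as soon as MOM cleavage is complete
Reagents that add atoms: DMDO, CC1(C)OO1 (supplies the C3 oxygen)
Why: Rubottom oxidation, in which the electron‑rich enol silane is epoxidised far faster than the two prenyl alkenes at −78 °C and on the face anti to the C2 aryl, so the C3–O bond is trans to the aryl (2,3‑trans, 3R); acidic methanolysis then opens the siloxy‑epoxide and removes TMS and the three MOM groups, and C2 is untouched (its descriptor changes from S to R only through the CIP priority switch).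

## Compound list

1 | 2,4,6‑trihydroxyacetophenone | CC(=O)c1c(O)cc(O)cc1O | starting material
2 | prenyl bromide (1‑bromo‑3‑methylbut‑2‑ene) | CC(C)=CCBr | starting material
3 | 1‑[2,4,6‑trihydroxy‑3‑(3‑methylbut‑2‑en‑1‑yl)phenyl]ethanone | CC(=O)c1c(O)cc(O)c(CC=C(C)C)c1O | intermediate
4 | chloromethyl methyl ether (MOMCl) | COCCl | starting material
5 | 1‑[2‑hydroxy‑4,6‑bis(methoxymethoxy)‑3‑(3‑methylbut‑2‑en‑1‑yl)phenyl]ethanone | CC(=O)c1c(O)c(CC=C(C)C)c(OCOC)cc1OCOC | intermediate
6 | N,N‑dimethylformamide dimethyl acetal | COC(OC)N(C)C | starting material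
7 | 5,7‑bis(methoxymethoxy)‑8‑(3‑methylbut‑2‑en‑1‑yl)‑4H‑chromen‑4‑one | O=c1ccoc2c(CC=C(C)C)c(OCOC)cc(OCOC)c12 | intermediate
8 | 4‑bromophenol | Oc1ccc(Br)cc1 | starting material
9 | 4‑bromo‑2‑(3‑methylbut‑2‑en‑1‑yl)phenol | CC(C)=CCc1cc(Br)ccc1O | intermediate
10 | 4‑bromo‑1‑(methoxymethoxy)‑2‑(3‑methylbut‑2‑en‑1‑yl)benzene | COCOc1ccc(Br)cc1CC=C(C)C | intermediate
11 | chlorotrimethylsilane | C[Si](C)(C)Cl | starting material
12 | (2S)‑4‑(trimethylsilyloxy)‑2H‑chromene enol silane (full name in step 6) | CC(C)=CCc1cc([C@H]2Oc3c(CC=C(C)C)c(OCOC)cc(OCOC)c3C(O[Si](C)(C)C)=C2)ccc1OCOC | intermediate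
13 | dimethyldioxirane (from acetone/Oxone) | CC1(C)OO1 | starting material
14 | Lespedezaflavanone C, (2R,3R) | CC(C)=CCc1cc([C@H]2Oc3c(CC=C(C)C)c(O)cc(O)c3C(=O)[C@@H]2O)ccc1O | target

## Summary

Total steps: 7. Longest linear sequence: 5 (steps 1 → 2 → 3 → 6 → 7).

Steps most likely to fail, with fallbacks:

- **Step 6 (dearomative arylation/silyl trapping).** Risks are low reactivity of the electron‑rich 5‑alkoxychromone, MOM lability towards TMSCl/ZnCl2, and the unverified facial sense. Fallback: drop the C2–aryl disconnection and condense 5 with 4‑(methoxymethoxy)‑3‑prenylbenzaldehyde (from 10 via ArLi/DMF) to the chalcone. Asymmetric nucleophilic epoxidation (Juliá–Colonna type) and acid‑mediated 6‑endo epoxide opening with MOM removal would then give the trans‑dihydroflavonol.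
- **Step 7 (Rubottom oxidation and acidic unmasking).** Risks are epoxidation of the prenyl groups by DMDO and acid‑induced chroman formation from the o‑prenylphenols. Fallback: convert 12 to its lithium enolate (MeLi, −78 °C, no free base) and hydroxylate with an N‑sulfonyloxaziridine, which does not epoxidise the prenyl alkenes at that temperature. In the same fallback the phenols are carried as TBS ethers so the final deprotection uses buffered fluoride (HF·pyridine) instead of acid.
- **Step 2 (regioselective bis‑MOM protection that fixes the 8‑prenyl pattern).** Risk is a mixture of 4,6‑ and 2,4‑bis‑MOM isomers. Fallback: install the prenyl by a dearomative para‑Claisen–Cope sequence. 5,7‑Dihydroxychromone is converted to its 7‑O‑MOM ether and then its 5‑O‑prenyl ether; Eu(fod)3 in CHCl3 at 60 °C gives 5‑hydroxy‑8‑prenyl‑7‑MOM‑chromone, with regiochemistry dictated by the two [3,3] shifts, and 5‑O‑MOM protection then gives 7.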